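Everything rests on closing the γ-lactone ring by the C7–C11 bond (elemane numbering). An α-diazo-α-(diethoxyphosphoryl)acetate on the equatorial O6 of the cyclohexane ring (C5–C10) gives a rhodium carbenoid that inserts into the equatorial C7–H bond, the methylene hydrogen flanked by the oxygenated carbons C6 and C8. One operation forms the trans-fused lactone ring (O6–C12–C11–C7–C6), sets C7 by retention and, through Horner–Wadsworth–Emmons methylenation of the phosphonate in the same flask, installs C11=C13. The precursor is the monocyclic elemane 18, already carrying the O8 side-chain ester, the C5 acrolein unit and the C10 methyl/vinyl centre, built from (+)-verbenone by cyclobutane cleavage.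

Key step: step 14

Remark: ring compounds are named with elemane numbering (ring C5–C10; C10 bears CH3 and vinyl, C5 the three-carbon side chain, C11–C13 are the lactone carbons); β is the face of the C10 methyl group and α that of the C10 vinyl group. (1R,5R)-verbenone and (R)-2-(2,2-dimethyl-1,3-dioxolan-4-yl)ethanol are assumed to be purchased.

Step 1
Reactants: 1 (1R,5R)-(+)-verbenone
Product: 2 (1R,4S,5S)-4,6,6-trimethyl-4-vinylbicyclo[3.1.1]heptan-2-one (vinyl anti to the CMe2 bridge)
Conditions: CH2=CHMgBr, CuI (cat.), THF, −40 → 0 °C; aq. NH4Cl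
Reagents that add atoms: vinylmagnesium bromide, C=C[Mg]Br
Why: copper-catalysed conjugate (1,4) addition of a vinyl Grignard reagent; the gem-dimethyl bridge shields one face of the enone, so vinyl enters anti to it and the new quaternary carbon (later C10) has vinyl trans to the carbon that becomes the C5 side chain.

Step 2
Reactants: 2 vinyl ketone
Product: 3 5β-(2-acetoxypropan-2-yl)-10β-methyl-10α-vinylcyclohex-7-en-8-yl acetate
Conditions: BF3·OEt2, Zn(OAc)2, Ac2O, 0 °C → rt
Reagents that add atoms: acetic anhydride, CC(=O)OC(C)=O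
Why: Lewis-acid-promoted cyclobutane fragmentation of a 6,6-dimethylbicyclo[3.1.1]heptan-2-one, in which the strained bond between the α-carbon and the CMe2 carbon breaks, acetate traps the tertiary cation and the enolate is acetylated, so the C7=C8 enol acetate forms regiospecifically while C5 and C10 are untouched.

Step 3
Reactants: 3 diacetate
Product: 5 5β-(2-hydroxypropan-2-yl)-10β-methyl-10α-vinylcyclohex-6-en-8-one, via α-phenylselanyl ketone 4 (not isolated)
Conditions: MeLi (4.2 equiv), THF, −78 → 0 °C; PhSeCl, −78 °C; then H2O2, pyridine, CH2Cl2, 0 °C → rt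
Reagents that add atoms: phenylselenenyl chloride, Cl[Se]c1ccccc1 (selenium in 4 only)
Why: methyllithium cleaves both acetates and releases the lithium enolate only towards C7, and α-selenenylation followed by selenoxide syn-elimination can then only give the C6=C7 enone because C8 is the carbonyl carbon.

Step 4
Reactants: 5 hydroxy enone
Product: 7 6α-hydroxy-5β-(2-hydroxypropan-2-yl)-10β-methyl-10α-vinylcyclohexan-8-one, via β-boryl ketone 6 (not isolated)
Conditions: B2pin2, CuCl (5 mol%), DPEphos (5 mol%), NaOtBu (10 mol%), MeOH, THF, rt; then NaBO3·4H2O, THF/H2O, rt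
Reagents that add atoms: bis(pinacolato)diboron, CC1(C)OB(OC1(C)C)B1OC(C)(C)C(C)(C)O1 (boron group in 6 only); sodium perborate, [Na+].[O-]OB=O
Why: copper(I)-catalysed conjugate borylation followed by perborate oxidation with retention; the boryl copper species should add to C6 anti to the bulky C5 carbinol and the axial C10 methyl, so the C6 oxygen ends α, trans to the C5 substituent.

Step 5
Reactants: 7 dihydroxy ketone
Product: 8 5β-(2-hydroxypropan-2-yl)-10β-methyl-10α-vinylcyclohexane-6α,8α-diol
Conditions: Li, NH3(l)/THF, −78 °C; NH4Cl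
Reagents that add atoms: none
Why: dissolving-metal reduction of the ketone should give the thermodynamically favoured equatorial 8α-alcohol, because the axial epimer would be 1,3-diaxial to the C10 methyl group; isolated alkenes are not reduced.

Step 6
Reactants: 9 (R)-2-(2,2-dimethyl-1,3-dioxolan-4-yl)ethan-1-ol
Product: 10 (R)-2-(2,2-dimethyl-1,3-dioxolan-4-yl)acetaldehyde
Conditions: Dess–Martin periodinane, NaHCO3, CH2Cl2, 0 °C → rt
Reagents that add atoms: none
Why: Dess–Martin oxidation of the primary alcohol to the aldehyde; the stereocentre is β to the carbonyl and is not epimerised.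

Step 7
Reactants: 10 aldehyde
Product: 11 (R)-2-(2,2-dimethyl-1,3-dioxolan-4-yl)acrylaldehyde
Conditions: 37% aq. CH2O, pyrrolidine (10 mol%), propionic acid (10 mol%), i-PrOH, 45 °C
Reagents that add atoms: formaldehyde, C=O
Why: amine-catalysed α-methylenation of the aldehyde (Mannich condensation, then β-elimination of the amine); the dioxolane stereocentre is not involved.

Step 8
Reactants: 11 α-methylene aldehyde
Product: 12 (R)-2-(2,2-dimethyl-1,3-dioxolan-4-yl)acrylic acid
Conditions: NaClO2, NaH2PO4, 2-methylbut-2-ene, t-BuOH/H2O, 0 °C → rt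
Reagents that add atoms: sodium chlorite, [Na+].[O-]Cl=O
Why: Pinnick oxidation converts the enal into the acrylic acid without touching the alkene, the acetonide or the stereocentre.

Step 9
Reactants: 8 triol; 12 side-chain acid
Product: 13 6α-hydroxy-5β-(2-hydroxypropan-2-yl)-10β-methyl-10α-vinylcyclohexan-8α-yl (R)-2-(2,2-dimethyl-1,3-dioxolan-4-yl)acrylate
Conditions: 12, 2,4,6-trichlorobenzoyl chloride, Et3N, THF, rt; then 8, DMAP, toluene, 0 °C → rt
Reagents that add atoms: none
Why: Yamaguchi esterification through the mixed anhydride of 12; of the three hydroxyls only the equatorial C8–OH between two methylene groups is unhindered, whereas C6–OH adjoins the C5 tertiary carbinol and the tertiary alcohol does not acylate.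

Step 10
Reactants: 13 mono-ester
Product: 14 6α-[2-(diethoxyphosphoryl)acetoxy] derivative of 13
Conditions: (EtO)2P(O)CH2CO2H, DCC, DMAP (cat.), CH2Cl2, 0 °C → rt
Reagents that add atoms: diethylphosphonoacetic acid, OC(=O)CP(=O)(OCC)OCC
Why: Steglich esterification of the only remaining secondary hydroxyl (C6–OH); the tertiary alcohol is inert under these conditions.

Step 11
Reactants: 14 phosphonoacetate
Product: 15 5β-isopropenyl compound (14 with the C5 carbinol dehydrated to prop-1-en-2-yl)
Conditions: Burgess reagent, toluene, 50 °C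
Reagents that add atoms: none
Why: Burgess dehydration (syn-elimination of the sulfamate of the only free, tertiary hydroxyl); proton loss from a methyl group is favoured over loss of the hindered C5–H, whose product would be a tetrasubstituted alkene with A(1,3) strain against the C10 substituents.

Step 12
Reactants: 15 isopropenyl compound
Product: 17 enal (15 with the C5 substituent oxidised to 3-oxoprop-1-en-2-yl), via allylic alcohol 16 (not isolated)
Conditions: SeO2 (0.3 equiv), t-BuOOH, CH2Cl2, rt; then MnO2, CH2Cl2, rt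
Reagents that add atoms: selenium dioxide, O=[Se]=O; tert-butyl hydroperoxide, CC(C)(C)OO
Why: selenium dioxide allylic oxidation (ene reaction, then [2,3]-shift) at the methyl group of the isopropenyl unit, the only electron-rich alkene with allylic hydrogens (the vinyl group has none, the acrylate is electron-poor), followed by MnO2 oxidation of the allylic alcohol to the enal.

Step 13
Reactants: 17 enal
Product: 18 6α-[2-diazo-2-(diethoxyphosphoryl)acetoxy] enal
Conditions: p-ABSA, DBU, MeCN, 0 °C
Reagents that add atoms: 4-acetamidobenzenesulfonyl azide, CC(=O)Nc1ccc(cc1)S(=O)(=O)N=[N+]=[N-]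
Why: Regitz diazo transfer from the sulfonyl azide to the DBU-generated phosphonoacetate anion, which is expected to be faster than addition of that anion to the hindered enal in the absence of lithium salts.

Step 14
Reactants: 18 diazo phosphonoacetate
Product: 20 acetonide of the target (trans-fused α-methylene-12,6α-olide), via α-phosphono lactone 19 (not isolated)
Conditions: Rh2(oct)4 (2 mol%), CH2Cl2, 45 °C; then KOtBu, (CH2O)n, THF, 0 °C → rt
Reagents that add atoms: formaldehyde (as paraformaldehyde), C=O
Why: Rh2(oct)4 decomposes the diazo ester to an electrophilic rhodium carbenoid that inserts into the C7–H bond through a concerted, asynchronous three-centre transition state with retention at C7, and the resulting α-phosphono lactone is deprotonated and olefinated by formaldehyde (Horner–Wadsworth–Emmons) to give C11=C13. The closest known reaction type is the rhodium(II)-catalysed 1,5 C–H insertion of cycloalkyl α-diazo-α-(diethoxyphosphoryl)acetates telescoped with Horner–Wadsworth–Emmons methylenation to α-methylene-γ-butyrolactones. The lactone closes as a five-membered ring by 1,5-insertion (carbenoid carbon C11 onto the C–H bond β to O6), trans-fused to the cyclohexane. C7 is the only lasting new stereocentre and is fixed by retention: the equatorial O6 tether reaches the equatorial (β) C7–H, so C11 ends β and trans to O6, while the C11 epimers of 19 converge in the olefination. The step needs site selectivity for C7–Hβ over the axial C7–Hα and the axial tertiary C5–H (both would give cis-fused lactones) and chemoselectivity over four C=C bonds and the aldehyde. The all-equatorial chair (C5, C6 and C8 substituents equatorial, C10 methyl axial) should secure the former, and the latter rests on the alkenes being electron-poor (enal, acrylate) or remote (vinyl) and on C5–H being deactivated by the adjacent enal.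

Step 15
Reactants: 20 target acetonide
Product: 21 CNP0204284.1
Conditions: AcOH/H2O (4:1), 40 °C
Reagents that add atoms: none
Why: acid-catalysed hydrolysis of the acetonide; the enal, the lactone and both α-methylene esters should survive aqueous acetic acid, and no stereocentre is touched.

Compound list
1 | (1R,5R)-(+)-verbenone, (1R,5R)-4,6,6-trimethylbicyclo[3.1.1]hept-3-en-2-one | CC1=CC(=O)[C@@H]2C[C@H]1C2(C)C | starting material
2 | (1R,4S,5S)-4,6,6-trimethyl-4-vinylbicyclo[3.1.1]heptan-2-one (vinyl anti to the CMe2 bridge) | C=C[C@]1(C)CC(=O)[C@@H]2C[C@H]1C2(C)C | intermediate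
3 | 5β-(2-acetoxypropan-2-yl)-10β-methyl-10α-vinylcyclohex-7-en-8-yl acetate (C7=C8 enol acetate) | C=C[C@]1(C)CC(OC(C)=O)=CC[C@H]1C(C)(C)OC(C)=O | intermediate
4 | 5β-(2-hydroxypropan-2-yl)-10β-methyl-7-(phenylselanyl)-10α-vinylcyclohexan-8-one (C7 epimers) | C=C[C@]1(C)CC(=O)C([Se]c2ccccc2)C[C@H]1C(C)(C)O | intermediate
5 | 5β-(2-hydroxypropan-2-yl)-10β-methyl-10α-vinylcyclohex-6-en-8-one | C=C[C@]1(C)CC(=O)C=C[C@H]1C(C)(C)O | intermediate
6 | 5β-(2-hydroxypropan-2-yl)-10β-methyl-6α-(pinacolatoboryl)-10α-vinylcyclohexan-8-one | C=C[C@]1(C)CC(=O)C[C@H](B2OC(C)(C)C(C)(C)O2)[C@H]1C(C)(C)O | intermediate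
7 | 6α-hydroxy-5β-(2-hydroxypropan-2-yl)-10β-methyl-10α-vinylcyclohexan-8-one | C=C[C@]1(C)CC(=O)C[C@H](O)[C@H]1C(C)(C)O | intermediate
8 | 5β-(2-hydroxypropan-2-yl)-10β-methyl-10α-vinylcyclohexane-6α,8α-diol | C=C[C@]1(C)C[C@H](O)C[C@H](O)[C@H]1C(C)(C)O | intermediate
9 | (R)-2-(2,2-dimethyl-1,3-dioxolan-4-yl)ethan-1-ol | OCC[C@@H]1COC(C)(C)O1 | starting material
10 | (R)-2-(2,2-dimethyl-1,3-dioxolan-4-yl)acetaldehyde | O=CC[C@@H]1COC(C)(C)O1 | intermediate
11 | (R)-2-(2,2-dimethyl-1,3-dioxolan-4-yl)acrylaldehyde | O=CC(=C)[C@@H]1COC(C)(C)O1 | intermediate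
12 | (R)-2-(2,2-dimethyl-1,3-dioxolan-4-yl)acrylic acid | OC(=O)C(=C)[C@@H]1COC(C)(C)O1 | intermediate
13 | 6α-hydroxy-5β-(2-hydroxypropan-2-yl)-10β-methyl-10α-vinylcyclohexan-8α-yl (R)-2-(2,2-dimethyl-1,3-dioxolan-4-yl)acrylate | C=C[C@]1(C)C[C@H](OC(=O)C(=C)[C@@H]2COC(C)(C)O2)C[C@H](O)[C@H]1C(C)(C)O | intermediate
14 | 6α-[2-(diethoxyphosphoryl)acetoxy] derivative of 13 (tertiary alcohol free) | C=C[C@]1(C)C[C@H](OC(=O)C(=C)[C@@H]2COC(C)(C)O2)C[C@H](OC(=O)CP(=O)(OCC)OCC)[C@H]1C(C)(C)O | intermediate
15 | 6α-[2-(diethoxyphosphoryl)acetoxy]-10β-methyl-5β-(prop-1-en-2-yl)-10α-vinylcyclohexan-8α-yl (R)-2-(2,2-dimethyl-1,3-dioxolan-4-yl)acrylate | C=C[C@]1(C)C[C@H](OC(=O)C(=C)[C@@H]2COC(C)(C)O2)C[C@H](OC(=O)CP(=O)(OCC)OCC)[C@H]1C(C)=C | intermediate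
16 | as 15, with 5β-(3-hydroxyprop-1-en-2-yl) | C=C[C@]1(C)C[C@H](OC(=O)C(=C)[C@@H]2COC(C)(C)O2)C[C@H](OC(=O)CP(=O)(OCC)OCC)[C@H]1C(=C)CO | intermediate
17 | as 15, with 5β-(3-oxoprop-1-en-2-yl) | C=C[C@]1(C)C[C@H](OC(=O)C(=C)[C@@H]2COC(C)(C)O2)C[C@H](OC(=O)CP(=O)(OCC)OCC)[C@H]1C(=C)C=O | intermediate
18 | as 17, with 6α-[2-diazo-2-(diethoxyphosphoryl)acetoxy] | C=C[C@]1(C)C[C@H](OC(=O)C(=C)[C@@H]2COC(C)(C)O2)C[C@H](OC(=O)C(=[N+]=[N-])P(=O)(OCC)OCC)[C@H]1C(=C)C=O | intermediate
19 | 11-(diethoxyphosphoryl)-15-oxoelema-1,3-dien-12,6α-olid-8α-yl (R)-2-(2,2-dimethyl-1,3-dioxolan-4-yl)acrylate (trans-fused lactone, C11 epimers) | C=C[C@]1(C)C[C@H](OC(=O)C(=C)[C@@H]3COC(C)(C)O3)[C@H]2C(P(=O)(OCC)OCC)C(=O)O[C@@H]2[C@H]1C(=C)C=O | intermediate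
20 | 15-oxoelema-1,3,11(13)-trien-12,6α-olid-8α-yl (R)-2-(2,2-dimethyl-1,3-dioxolan-4-yl)acrylate (acetonide of the target) | C=C[C@]1(C)C[C@H](OC(=O)C(=C)[C@@H]3COC(C)(C)O3)[C@H]2C(=C)C(=O)O[C@@H]2[C@H]1C(=C)C=O | intermediate
21 | CNP0204284.1, 8α-[(R)-3,4-dihydroxy-2-methylenebutanoyloxy]-15-oxoelema-1,3,11(13)-trien-12,6α-olide | C=C[C@]1(C)C[C@H](OC(=O)C(=C)[C@@H](O)CO)[C@H]2C(=C)C(=O)O[C@@H]2[C@H]1C(=C)C=O | target

Total step count: 15. Longest linear sequence: 12 steps (steps 1–5 and 9–15); the side-chain acid takes 3 steps (6–8).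

Steps most likely to fail

1. Step 14. The C7–H bond is inductively deactivated by the oxygen functions on both C6 and C8, so insertion may be slower than carbenoid dimerisation, capture by traces of water, or attack on the side-chain and aldehyde functions. Fallback (sets out from 8, comes back at 20): the side chain is left off until the lactone is made, so that a silyloxy group replaces the acyloxy group next to C7 and no side-chain functions are present. Triol 8 is silylated at the unhindered 8α-hydroxyl (TESCl, imidazole, CH2Cl2, −20 °C) to give 8α-triethylsilyl ether F1. Acylation of the C6 hydroxyl (diethylphosphonoacetic acid, DCC, DMAP) gives phosphonoacetate F2 and Burgess dehydration gives isopropenyl compound F3. SeO2/t-BuOOH then MnO2 leads through allylic alcohol F4 to enal F5, and diazo transfer (p-ABSA, DBU) gives diazo ester F6. Rh2(oct)4 followed by KOtBu/(CH2O)n should give, through α-phosphono lactone F7, α-methylene lactone silyl ether F8. HF·pyridine in THF frees 8α-hydroxy lactone F9, which is esterified with 12 under Yamaguchi conditions to give 20.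

2. Step 13. The phosphonate carbanion may add to the enal aldehyde (Horner–Wadsworth–Emmons reaction), or DBU may add to the enal, before the diazo transfer is complete. Fallback (sets out from 15, comes back at 18): the oxidation of step 12 is stopped after the SeO2/t-BuOOH stage and allylic alcohol 16 is isolated. Diazo transfer (p-ABSA, DBU, MeCN) on 16, which carries no aldehyde, gives diazo allylic alcohol F10. MnO2 then oxidises the allylic alcohol without touching the acceptor-substituted diazo group and gives 18.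

3. Step 9. Acylation may not discriminate well enough between the C8 and C6 hydroxyls, or may run on to the bis-ester. Fallback (sets out from 7, comes back at 13): the two secondary hydroxyls are told apart by configuration instead of hindrance. L-Selectride (THF, −78 °C) should attack the C8 ketone of 7 from the equatorial direction, away from the axial C10 methyl, and give 8β-epimeric triol F11 with an axial C8 hydroxyl. Mitsunobu esterification with 12 (PPh3, DIAD, toluene) can invert only C8, because displacement at C6 would have to pass the axial C10 methyl and the C5 carbinol and the tertiary alcohol does not react; it gives 13.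

Further compounds
F1 | step 14 | 6α-hydroxy-5β-(2-hydroxypropan-2-yl)-10β-methyl-8α-(triethylsilyloxy)-10α-vinylcyclohexane | C=C[C@]1(C)C[C@H](O[Si](CC)(CC)CC)C[C@H](O)[C@H]1C(C)(C)O
F2 | step 14 | 6α-[2-(diethoxyphosphoryl)acetoxy] derivative of F1 | C=C[C@]1(C)C[C@H](O[Si](CC)(CC)CC)C[C@H](OC(=O)CP(=O)(OCC)OCC)[C@H]1C(C)(C)O
F3 | step 14 | 5β-isopropenyl compound from F2 | C=C[C@]1(C)C[C@H](O[Si](CC)(CC)CC)C[C@H](OC(=O)CP(=O)(OCC)OCC)[C@H]1C(C)=C
F4 | step 14 | allylic alcohol from F3, 5β-(3-hydroxyprop-1-en-2-yl) | C=C[C@]1(C)C[C@H](O[Si](CC)(CC)CC)C[C@H](OC(=O)CP(=O)(OCC)OCC)[C@H]1C(=C)CO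
F5 | step 14 | enal from F4, 5β-(3-oxoprop-1-en-2-yl) | C=C[C@]1(C)C[C@H](O[Si](CC)(CC)CC)C[C@H](OC(=O)CP(=O)(OCC)OCC)[C@H]1C(=C)C=O
F6 | step 14 | 6α-[2-diazo-2-(diethoxyphosphoryl)acetoxy] enal with 8α-triethylsilyloxy group | C=C[C@]1(C)C[C@H](O[Si](CC)(CC)CC)C[C@H](OC(=O)C(=[N+]=[N-])P(=O)(OCC)OCC)[C@H]1C(=C)C=O
F7 | step 14 | 11-(diethoxyphosphoryl)-15-oxo-8α-(triethylsilyloxy)elema-1,3-dien-12,6α-olide (C11 epimers) | C=C[C@]1(C)C[C@H](O[Si](CC)(CC)CC)[C@H]2C(P(=O)(OCC)OCC)C(=O)O[C@@H]2[C@H]1C(=C)C=O
F8 | step 14 | 15-oxo-8α-(triethylsilyloxy)elema-1,3,11(13)-trien-12,6α-olide | C=C[C@]1(C)C[C@H](O[Si](CC)(CC)CC)[C@H]2C(=C)C(=O)O[C@@H]2[C@H]1C(=C)C=O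
F9 | step 14 | 8α-hydroxy-15-oxoelema-1,3,11(13)-trien-12,6α-olide | C=C[C@]1(C)C[C@H](O)[C@H]2C(=C)C(=O)O[C@@H]2[C@H]1C(=C)C=O
F10 | step 13 | diazo allylic alcohol, 16 with 6α-[2-diazo-2-(diethoxyphosphoryl)acetoxy] | C=C[C@]1(C)C[C@H](OC(=O)C(=C)[C@@H]2COC(C)(C)O2)C[C@H](OC(=O)C(=[N+]=[N-])P(=O)(OCC)OCC)[C@H]1C(=C)CO
F11 | step 9 | 5β-(2-hydroxypropan-2-yl)-10β-methyl-10α-vinylcyclohexane-6α,8β-diol | C=C[C@]1(C)C[C@@H](O)C[C@H](O)[C@H]1C(C)(C)O
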